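The runs are simulated on assumed constants, noise included.

The constants of the steps were hidden from me, so I worked from a difference in the readings of the grey run, which is this very flask followed so far.

- grey: starting material 0.40 M; coupling partner 1.2 equiv (fed, over 25 s); protic impurity 0.12 M; free catalyst 0.059 mol%; the very flask that is asked about, followed so far
- flask: starting material 0.40 M; coupling partner 1.20 equiv (fed, over 25 s); protic impurity 0.120 M; free catalyst 0.059 mol%; time 2.0 min

grey run (percent of the starting material charged)

| time / s | catalyst intermediate A / % | product / % | starting material / % | catalyst intermediate B / % | catalyst intermediate C / % |
|---|---|---|---|---|---|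
| 10.0 | 0.2 | 0.6 | 97.8 | 0.6 | 0 |
| 15.0 | 0 | 0.9 | 96.7 | 0.2 | 0.3 |
| 30.0 | 0 | 3.0 | 92.6 | 0 | 0 |
| 50.0 | 0 | 6.2 | 88.9 | 0.4 | 0 |

(readings scatter by 0.3 percentage points)

- the species in which most of what was charged as starting material, at 2.0 min sits (catalyst intermediate B / catalyst intermediate C / product / catalyst intermediate A / starting material)
- the largest share itself, whichever of these holds it, in percent of the starting material charged

- candidate steps: starting material + free catalyst -> catalyst intermediate A; coupling partner + catalyst intermediate A <-> catalyst intermediate B; catalyst intermediate B -> by-product + catalyst intermediate C; catalyst intermediate C -> free catalyst + product; starting material + protic impurity -> quenched substrate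

I turned the question round. The catalyst intermediates together hold no more than the loading of 0.059 mol%, far less than the 6.2% of product read at 50.0 s, so the opposite outcome meant product overtaking starting material. I therefore set the level point of those two as the zero of my scale.

At 50.0 s the gap between them stood at 83 percentage points. It had narrowed by 6.9 points over the preceding 20.0 s, after the feed had ended at 25 s, with each reading scattering by 0.3 points. Held straight at that pace, the gap reached zero at 4.83 min, the crossing time, the moment at which the pace read brings starting material and product level. The asked 2.0 min lay before it, and for product to draw level by then the gap in this flask had to close 3.42 times as fast as I read it. So I expected starting material to stay ahead, though my reckoning gave an order and no share.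

The forecast said starting material at 75%, “still by far the largest share”.

The flask gave starting material at 73.0%, with product at 15.3%.

    starting material + free catalyst → catalyst intermediate A (k = 26.0 M⁻¹ s⁻¹)
    coupling partner + catalyst intermediate A ⇌ catalyst intermediate B (K = 0.820 M⁻¹, k = 210 M⁻¹ s⁻¹)
    catalyst intermediate B → by-product + catalyst intermediate C (k = 15.0 s⁻¹)
    catalyst intermediate C → free catalyst + product (k = 18.0 s⁻¹)
    starting material + protic impurity → quenched substrate (k = 0.0120 M⁻¹ s⁻¹)

Taken alone, with the other concentrations held at their charge, the passing of starting material and protic impurity into quenched substrate has a pseudo-first-order half-life of 8.0 min, long against 2.0 min. The gap in the flask still stood at 58 points at 2.0 min, with my reckoned crossing time of 4.83 min ahead. The same flask read at 8.0 min, later than that reckoned time, held most in product, at 51.4% against 26.7% of starting material.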